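Follow one first end group out of the solid in Wednesday's flask, and ask its chances at each fork.

the same everywhere: second end groups 0.475 mM

|  | solid first end groups | remark | time |
|---|---|---|---|
| Wednesday's | 0.50 mM | the very flask that is asked about, followed so far |  |
| Saturday's | 0.25 mM | run made earlier |  |
| flask | 0.50 mM |  | 30 min |

- Wednesday's (time / min: links / %, rings / %): 0.833: 75.8, 18.1; 2.50: 75.9, 18.4; 4.00: 76.1, 19.0; 6.00: 76.0, 18.6; 10.0: 76.3, 19.2
- Saturday's (time / min: links / %, rings / %): 6.00: 90.1, 10.5; 12.0: 91.0, 9.8; 20.0: 90.6, 9.3; 25.0: 89.9, 10.7; 30.0: 90.4, 10.2

(standard deviation of a reading: 0.5 percentage points)

- as a solid, counted per litre of solution: solid first end groups
- candidate steps: first end groups + second end groups -> links; first end groups + second end groups -> rings; solid first end groups <-> first end groups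
- at the start none of the solid first end groups is in solution
- what has only dissolved of solid first end groups counts as not reacted
- the reaction counts as stopped when no species that holds the solid first end groups changes by six tenths of a point or more over the second half of the time
- first end groups means what is dissolved; the solid is not counted in it

- at 30 min, what has stopped the reaction, if anything has (for what has run out or reacted, a solid counts together with what of it has only dissolved) (it is still moving / all of the solid first end groups has reacted / the second end groups has run out first / forward and back rates have come level)
- links at 30 min, in percent of the solid first end groups charged
- rings at 30 min, in percent of the solid first end groups charged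
- first end groups at 30 min, in percent of the solid first end groups charged

What can become of it? It dissolves, then becomes a link or a ring, and by the candidate steps either fate costs one second end group.

So what is its chance of reacting at all? In Wednesday's flask there are fewer second end groups than solid first end groups, so the second end groups are the limiting reagent. If the second end groups are used up, the chance is the charge of second end groups divided by the charge of solid first end groups, 95.0%: the partner chance.

Does the rule hold on Saturday's run? There the same ratio is 190%, with more second end groups than solid first end groups, and the last links plus rings read 101%, the whole charge within scatter.

But Wednesday's sums go from 93.9% at the first reading to 95.5% at the last: is that flask still moving? The last sum stands above the partner chance, and each reading scatters by 0.5 percentage points, so I read scatter, not drift.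

And the fork itself? Rings take 20.1% of what reacted in Wednesday's last reading, but 10.1% in Saturday's, so I keep Wednesday's own share.

My reckoning for Wednesday's flask at 30 min is rings 19.1%, links 75.9% and first end groups 5.00%, if the remainder has dissolved, which no reading shows.

The forecast says the second end groups has run out first, with links 76.2%, rings 18.8% and first end groups 5%, from “the 95% ceiling set by the second end groups”. Its rings differ from mine by 0.3 points.

The flask gives, at 30 min: the second end groups has run out first, with links 76.0%, rings 19.0% and first end groups 5.00%, the 5.00% that the partner chance leaves, while 0% of the second end groups remains.

    first end groups + second end groups → links (k = 599 M⁻¹ s⁻¹)
    first end groups + second end groups → rings, rate k2*[first end groups] as long as [second end groups] is above zero (k = 0.0214 s⁻¹)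
    solid first end groups ⇌ first end groups, rate k3*(cs3 - [first end groups]) while solid is left; crystals form when [first end groups] > cs3 (solubility = 0.170 mM, k = 3.53 s⁻¹)

At 0.500 mM of second end groups, that answer for first end groups has moved by 5 points. In the neighbouring flask with 0.85 mM of solid first end groups, the partner chance is 55.9%, and links 44.7% plus rings 11.2% come to 55.9%.

Readings and results are simulated for an exercise; noise was put on by code.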